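**Plan**
Retrosynthesis: the four O–Si bonds are cut first, then C2–C1′ (ring B to C2), then O1–C2 and C2–C3 of ring C back to an o-hydroxyacetophenone, and last ring A at C8a–C8, C7–C6 and C8a–C4a, which leaves a diazo enone and a siloxyalkyne.
Enabling feature: ring A (C4a, C5, C6, C7, C8, C8a) is a 1,2,3,4-tetrasubstituted benzene with the C8 chain between O1-bearing C8a and hydroxylated C7 and the C4 acyl carbon on C4a, which is the pattern a vinylketene–siloxyalkyne benzannulation delivers.
Forward: ring A is built around the finished (E)-side chain (steps 1–7), with the acetyl group carried through the photochemistry as its dimethyl ketal; ring C follows as a chromone (step 8); ring B arrives as an arylboronic acid (step 11); global desilylation ends the route.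
Stereochemistry: C2 (S) comes from ligand-controlled palladium-catalysed conjugate arylation of the chromone; the (E)-alkene is set in the SN2′ opening of isoprene monoxide and is not touched again.

Key step: step 7

Assumption: the (R)-configured pyridine–oxazoline ligand is taken to deliver the aryl group to the chromone face that gives 2S, by analogy with the sense of addition to cyclic enones; if a first run shows the opposite sense, the ligand antipode is used.

**Route**

Step 1
Reactants: 1 methyl 2,2-dimethoxypropanoate; 2 1-(triphenylphosphoranylidene)propan-2-one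
Product: 4 (E)-5,5-dimethoxyhex-3-en-2-one, via 2,2-dimethoxypropanal 3 (not isolated)
Conditions: i-Bu2AlH, CH2Cl2, −78 °C; MeOH, aq. potassium sodium tartrate; dried CH2Cl2 layer + 2, 40 °C
Reagents that add atoms: none
Why: Half-reduction of the α,α-dialkoxy ester should stop at the chelated aluminium hemiacetal, and the volatile aldehyde is taken in solution into a Wittig reaction with the ketone-stabilised ylide, which should give the (E)-enone.

Step 2
Reactants: 4 (E)-5,5-dimethoxyhex-3-en-2-one
Product: 7 (E)-1-diazo-5,5-dimethoxyhex-3-en-2-one, via lithium enolate 5 (not isolated), via trifluoroacetyl diketone 6 (not isolated)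
Conditions: LiN(SiMe3)2, THF, −78 °C; CF3CO2CH2CF3; aq. NaH2PO4 work-up; then MsN3, Et3N, H2O, MeCN, rt
Reagents that add atoms: methanesulfonyl azide, CS(=O)(=O)N=[N+]=[N-]
Why: Detrifluoroacetylative diazo transfer (a Regitz-type transfer to the activated trifluoroacetyl ketone) places the diazo group on the methyl carbon, the only enolisable site because C5 is a ketal carbon, and it avoids diazomethane, which would add to the enone double bond.

Step 3
Reactants: 8 2-methyl-2-vinyloxirane (racemic)
Product: 9 (E)-4-chloro-2-methylbut-2-en-1-ol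
Conditions: TiCl4, CH2Cl2, −85 °C; aq. HCl quench
Reagents that add atoms: titanium tetrachloride, Cl[Ti](Cl)(Cl)Cl
Why: Lewis-acid activation of the vinyl epoxide and SN2′ delivery of chloride to the alkene terminus opens the ring with allylic transposition, a known opening that should set the (E)-trisubstituted alkene here; any Z isomer is removed by chromatography at 10.

Step 4
Reactants: 9 (E)-4-chloro-2-methylbut-2-en-1-ol
Product: 10 (E)-tert-butyl[(4-chloro-2-methylbut-2-en-1-yl)oxy]dimethylsilane
Conditions: TBSCl, imidazole, CH2Cl2, 0 °C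
Reagents that add atoms: tert-butyldimethylsilyl chloride, CC(C)(C)[Si](C)(C)Cl
Why: Imidazole-promoted silylation of a primary alcohol is routine, and the allylic chloride should be untouched at 0 °C.

Step 5
Reactants: 10 (E)-tert-butyl[(4-chloro-2-methylbut-2-en-1-yl)oxy]dimethylsilane; 11 ethynylmagnesium bromide
Product: 12 (E)-tert-butyldimethyl[(2-methylhex-2-en-5-yn-1-yl)oxy]silane
Conditions: 11 (excess), CuCl (10 mol%), THF, 0 → 45 °C
Reagents that add atoms: none
Why: Copper-catalysed cross-coupling of an alkynyl Grignard reagent with a primary allylic chloride should give the skipped enyne by direct displacement, because the γ-carbon is fully substituted, with the alkene geometry retained.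

Step 6
Reactants: 12 (E)-tert-butyldimethyl[(2-methylhex-2-en-5-yn-1-yl)oxy]silane
Product: 15 (E)-6-(tert-butyldimethylsilyloxy)-5-methyl-1-(triisopropylsilyloxy)hex-4-en-1-yne, via lithium acetylide 13 (not isolated), via lithium ynolate 14 (not isolated)
Conditions: LiN(SiMe3)2 (2.2 equiv), THF, −78 °C; anhydrous t-BuOOH, −78 → 0 °C; TIPSOTf, −78 °C; chromatography on Et3N-treated silica
Reagents that add atoms: tert-butyl hydroperoxide, CC(C)(C)OO; triisopropylsilyl trifluoromethanesulfonate, CC(C)[Si](C(C)C)(C(C)C)OS(=O)(=O)C(F)(F)F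
Why: Oxidation of the lithium acetylide by lithium tert-butyl peroxide (acetylide-to-ynolate oxidation) and O-silylation of the ynolate with the bulky silyl triflate is the standard route to triisopropylsiloxyalkynes, and the amide base is too weak to remove the doubly activated CH2 protons.

Step 7
Reactants: 7 (E)-1-diazo-5,5-dimethoxyhex-3-en-2-one; 15 (E)-6-(tert-butyldimethylsilyloxy)-5-methyl-1-(triisopropylsilyloxy)hex-4-en-1-yne
Product: 21 1-[2-hydroxy-3-[(E)-4-(tert-butyldimethylsilyloxy)-3-methylbut-2-enyl]-4-(triisopropylsilyloxy)phenyl]ethanone, via vinylketene 16 (not isolated), via vinylcyclobutenone 17 (not isolated), via dienylketene 18 (not isolated), via cyclohexadienone 19 (not isolated), via ketal phenol 20 (not isolated)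
Conditions: 15 (slight excess), hν (254 nm, low-pressure Hg lamp, quartz), ClCH2CH2Cl, rt; then 80 °C; then PPTS (cat.), acetone–H2O, rt
Reagents that add atoms: water, O
Why: Irradiation expels N2 from 7 and Wolff rearrangement (1,2-shift of the alkenyl group) gives vinylketene 16, whose carbonyl carbon is attacked by the oxygen-remote carbon of siloxyalkyne 15 in a regioselective [2+2] cycloaddition to cyclobutenone 17, forming C8a–C8 and C7–C6. Cyclobutenone 17 opens by 4π electrocyclic cleavage (under the lamp or on warming) to dienylketene 18, ring A closes by thermal 6π electrocyclisation (C8a–C4a) to cyclohexadienone 19, this tautomerises to phenol 20, and the wet-acid finish frees the acetyl group from its ketal. The closest known reaction is the Danheiser benzannulation of α,β-unsaturated α′-diazo ketones with trialkylsiloxyalkynes, which gives resorcinol monosilyl ethers. No stereocentre is formed. The step needs only regiocontrol in the ketene–alkyne union, and the polarisation of the ynol ether secures it, so the side chain must end on C8 between the new phenol oxygen (the future O1) and the siloxy carbon C7, with the masked acetyl on C4a. The ketal keeps the intermediate from being a γ-oxo vinylketene, which could photoisomerise and close to a pyranone; it resists acid while conjugated to the enone and becomes labile once it sits on the electron-rich phenol.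

Step 8
Reactants: 21 1-[2-hydroxy-3-[(E)-4-(tert-butyldimethylsilyloxy)-3-methylbut-2-enyl]-4-(triisopropylsilyloxy)phenyl]ethanone; 22 N,N-dimethylformamide dimethyl acetal
Product: 24 8-[(E)-4-(tert-butyldimethylsilyloxy)-3-methylbut-2-enyl]-7-(triisopropylsilyloxy)-4H-chromen-4-one, via enaminone 23 (not isolated)
Conditions: 22, toluene, 90 °C; evaporate; AcOH (5 equiv), toluene, 80 °C
Reagents that add atoms: none
Why: Condensation of the methyl ketone with the formamide acetal gives the enaminone, and acid-promoted addition of the C8a phenol to its β-carbon with loss of dimethylamine (the standard enaminone route to chromones) should close ring C without cleaving the silyl ethers in a non-hydroxylic medium.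

Step 9
Reactants: 25 4-bromobenzene-1,2-diol
Product: 26 4-bromo-1,2-bis(tert-butyldimethylsilyloxy)benzene
Conditions: TBSCl (2.3 equiv), imidazole, DMF, rt
Reagents that add atoms: tert-butyldimethylsilyl chloride, CC(C)(C)[Si](C)(C)Cl
Why: Double silylation of a catechol with a silyl chloride and imidazole is routine.

Step 10
Reactants: 26 4-bromo-1,2-bis(tert-butyldimethylsilyloxy)benzene
Product: 29 [3,4-bis(tert-butyldimethylsilyloxy)phenyl]boronic acid, via aryllithium 27 (not isolated), via lithium triisopropoxyborate 28 (not isolated)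
Conditions: n-BuLi, THF, −78 °C; B(Oi-Pr)3, −78 °C → rt; 1 M HCl, 0 °C
Reagents that add atoms: triisopropyl borate, CC(C)OB(OC(C)C)OC(C)C; water, O
Why: Bromine–lithium exchange, borylation of the aryllithium and mild hydrolysis of the ate complex is the standard boronic acid synthesis, and because the lithium is not ortho to a silyloxy group no silyl shift to carbon can occur.

Step 11
Reactants: 24 8-[(E)-4-(tert-butyldimethylsilyloxy)-3-methylbut-2-enyl]-7-(triisopropylsilyloxy)-4H-chromen-4-one; 29 [3,4-bis(tert-butyldimethylsilyloxy)phenyl]boronic acid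
Product: 30 (2S)-2-[3,4-bis(tert-butyldimethylsilyloxy)phenyl]-8-[(E)-4-(tert-butyldimethylsilyloxy)-3-methylbut-2-enyl]-7-(triisopropylsilyloxy)chroman-4-one
Conditions: Pd(OCOCF3)2 (10 mol%), (R)-4-tert-butyl-2-(pyridin-2-yl)-4,5-dihydrooxazole (12 mol%), NH4PF6, H2O, ClCH2CH2Cl, 60 °C
Reagents that add atoms: none
Why: Asymmetric conjugate addition of an arylboronic acid to a chromone under cationic divalent palladium with a chiral pyridine–oxazoline ligand proceeds by aryl transfer from boron, face-selective insertion of the C2=C3 bond and protonolysis of the palladium enolate, and the tert-butyl group of the ligand should direct the aryl group to the C2 face that gives the S configuration.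

Step 12
Reactants: 30 (2S)-2-[3,4-bis(tert-butyldimethylsilyloxy)phenyl]-8-[(E)-4-(tert-butyldimethylsilyloxy)-3-methylbut-2-enyl]-7-(triisopropylsilyloxy)chroman-4-one
Product: 31 (2S)-2-(3,4-dihydroxyphenyl)-7-hydroxy-8-[(E)-4-hydroxy-3-methylbut-2-enyl]chroman-4-one (CNP0205253.1)
Conditions: Bu4NF, AcOH (1:1), THF, 0 °C → rt, under argon
Reagents that add atoms: none
Why: Fluoride-mediated desilylation should cleave the three aryl silyl ethers and the primary alkyl silyl ether, and the acetic acid buffer keeps the medium from becoming basic enough to open ring C by retro-oxa-Michael reaction, so the C2 configuration is preserved.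

**Compound list**

1 | methyl 2,2-dimethoxypropanoate | COC(=O)C(C)(OC)OC | starting material
2 | 1-(triphenylphosphoranylidene)propan-2-one | CC(=O)C=P(c1ccccc1)(c1ccccc1)c1ccccc1 | starting material
3 | 2,2-dimethoxypropanal | CC(OC)(OC)C=O | intermediate
4 | (E)-5,5-dimethoxyhex-3-en-2-one | CC(=O)/C=C/C(C)(OC)OC | intermediate
5 | lithium (3E)-5,5-dimethoxyhexa-1,3-dien-2-olate | [Li+].C=C([O-])/C=C/C(C)(OC)OC | intermediate
6 | (5E)-1,1,1-trifluoro-7,7-dimethoxyoct-5-ene-2,4-dione | CC(OC)(OC)/C=C/C(=O)CC(=O)C(F)(F)F | intermediate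
7 | (E)-1-diazo-5,5-dimethoxyhex-3-en-2-one | CC(OC)(OC)/C=C/C(=O)C=[N+]=[N-] | intermediate
8 | 2-methyl-2-vinyloxirane (racemic) | CC1(C=C)CO1 | starting material
9 | (E)-4-chloro-2-methylbut-2-en-1-ol | C/C(=C\CCl)CO | intermediate
10 | (E)-tert-butyl[(4-chloro-2-methylbut-2-en-1-yl)oxy]dimethylsilane | C/C(=C\CCl)CO[Si](C)(C)C(C)(C)C | intermediate
11 | ethynylmagnesium bromide | C#C[Mg]Br | starting material
12 | (E)-tert-butyldimethyl[(2-methylhex-2-en-5-yn-1-yl)oxy]silane | C/C(=C\CC#C)CO[Si](C)(C)C(C)(C)C | intermediate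
13 | lithium (E)-6-(tert-butyldimethylsilyloxy)-5-methylhex-4-en-1-yn-1-ide | [Li+].C/C(=C\CC#[C-])CO[Si](C)(C)C(C)(C)C | intermediate
14 | lithium (E)-6-(tert-butyldimethylsilyloxy)-5-methylhex-4-en-1-yn-1-olate | [Li+].C/C(=C\CC#C[O-])CO[Si](C)(C)C(C)(C)C | intermediate
15 | (E)-6-(tert-butyldimethylsilyloxy)-5-methyl-1-(triisopropylsilyloxy)hex-4-en-1-yne | C/C(=C\CC#CO[Si](C(C)C)(C(C)C)C(C)C)CO[Si](C)(C)C(C)(C)C | intermediate
16 | (3E)-5,5-dimethoxyhexa-1,3-dien-1-one | O=C=C/C=C/C(C)(OC)OC | intermediate
17 | 2-[(E)-4-(tert-butyldimethylsilyloxy)-3-methylbut-2-enyl]-4-[(E)-3,3-dimethoxybut-1-enyl]-3-(triisopropylsilyloxy)cyclobut-2-en-1-one (racemic) | C/C(=C\CC1=C(O[Si](C(C)C)(C(C)C)C(C)C)C(/C=C/C(C)(OC)OC)C1=O)CO[Si](C)(C)C(C)(C)C | intermediate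
18 | (3E,5E)-2-[(E)-4-(tert-butyldimethylsilyloxy)-3-methylbut-2-enyl]-7,7-dimethoxy-3-(triisopropylsilyloxy)octa-1,3,5-trien-1-one | C/C(=C\CC(=C=O)/C(O[Si](C(C)C)(C(C)C)C(C)C)=C\C=C\C(C)(OC)OC)CO[Si](C)(C)C(C)(C)C | intermediate
19 | 6-(1,1-dimethoxyethyl)-2-[(E)-4-(tert-butyldimethylsilyloxy)-3-methylbut-2-enyl]-3-(triisopropylsilyloxy)cyclohexa-2,4-dien-1-one (racemic) | C/C(=C\CC1=C(O[Si](C(C)C)(C(C)C)C(C)C)C=CC(C(C)(OC)OC)C1=O)CO[Si](C)(C)C(C)(C)C | intermediate
20 | 6-(1,1-dimethoxyethyl)-2-[(E)-4-(tert-butyldimethylsilyloxy)-3-methylbut-2-enyl]-3-(triisopropylsilyloxy)phenol | C/C(=C\Cc1c(O[Si](C(C)C)(C(C)C)C(C)C)ccc(C(C)(OC)OC)c1O)CO[Si](C)(C)C(C)(C)C | intermediate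
21 | 1-[2-hydroxy-3-[(E)-4-(tert-butyldimethylsilyloxy)-3-methylbut-2-enyl]-4-(triisopropylsilyloxy)phenyl]ethanone | C/C(=C\Cc1c(O[Si](C(C)C)(C(C)C)C(C)C)ccc(C(C)=O)c1O)CO[Si](C)(C)C(C)(C)C | intermediate
22 | N,N-dimethylformamide dimethyl acetal | COC(OC)N(C)C | starting material
23 | (E)-3-(dimethylamino)-1-[2-hydroxy-3-[(E)-4-(tert-butyldimethylsilyloxy)-3-methylbut-2-enyl]-4-(triisopropylsilyloxy)phenyl]prop-2-en-1-one | C/C(=C\Cc1c(O[Si](C(C)C)(C(C)C)C(C)C)ccc(C(=O)/C=C/N(C)C)c1O)CO[Si](C)(C)C(C)(C)C | intermediate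
24 | 8-[(E)-4-(tert-butyldimethylsilyloxy)-3-methylbut-2-enyl]-7-(triisopropylsilyloxy)-4H-chromen-4-one | C/C(=C\Cc1c(O[Si](C(C)C)(C(C)C)C(C)C)ccc2c1OC=CC2=O)CO[Si](C)(C)C(C)(C)C | intermediate
25 | 4-bromobenzene-1,2-diol | Oc1ccc(Br)cc1O | starting material
26 | 4-bromo-1,2-bis(tert-butyldimethylsilyloxy)benzene | CC(C)(C)[Si](C)(C)Oc1ccc(Br)cc1O[Si](C)(C)C(C)(C)C | intermediate
27 | [3,4-bis(tert-butyldimethylsilyloxy)phenyl]lithium | [Li]c1ccc(O[Si](C)(C)C(C)(C)C)c(O[Si](C)(C)C(C)(C)C)c1 | intermediate
28 | lithium [3,4-bis(tert-butyldimethylsilyloxy)phenyl]tri(propan-2-yloxy)borate | [Li+].CC(C)O[B-](OC(C)C)(OC(C)C)c1ccc(O[Si](C)(C)C(C)(C)C)c(O[Si](C)(C)C(C)(C)C)c1 | intermediate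
29 | [3,4-bis(tert-butyldimethylsilyloxy)phenyl]boronic acid | OB(O)c1ccc(O[Si](C)(C)C(C)(C)C)c(O[Si](C)(C)C(C)(C)C)c1 | intermediate
30 | (2S)-2-[3,4-bis(tert-butyldimethylsilyloxy)phenyl]-8-[(E)-4-(tert-butyldimethylsilyloxy)-3-methylbut-2-enyl]-7-(triisopropylsilyloxy)chroman-4-one | C/C(=C\Cc1c(O[Si](C(C)C)(C(C)C)C(C)C)ccc2c1O[C@H](c1ccc(O[Si](C)(C)C(C)(C)C)c(O[Si](C)(C)C(C)(C)C)c1)CC2=O)CO[Si](C)(C)C(C)(C)C | intermediate
31 | (2S)-2-(3,4-dihydroxyphenyl)-7-hydroxy-8-[(E)-4-hydroxy-3-methylbut-2-enyl]chroman-4-one | C/C(=C\Cc1c(O)ccc2c1O[C@H](c1ccc(O)c(O)c1)CC2=O)CO | target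

**Count and risks**

Total steps: 12. Longest linear sequence: 8 steps (steps 3, 4, 5, 6, 7, 8, 11, 12, from 2-methyl-2-vinyloxirane).

Steps most likely to fail:

1. Step 7. The photogenerated vinylketene may dimerise or polymerise faster than the siloxyalkyne traps it, or the cascade may stall at the vinylcyclobutenone because the 6π closure must place the bulky ketal carbon on the ring. The fallback gives up the ring synthesis and substitutes a purchased ring A; it sets out from allylic chloride 10 and returns at 21. Commercial 1-(2,4-dihydroxyphenyl)ethanone is C-allylated with 10 in aqueous KOH at rt. Its dianion should react mainly at the carbon between the two oxygens, and the O-allyl and C5 isomers formed alongside are removed by chromatography, giving 1-[2,4-dihydroxy-3-[(E)-4-(tert-butyldimethylsilyloxy)-3-methylbut-2-enyl]phenyl]ethanone F1. TIPSCl and imidazole then silylate only the 4-OH, since the 2-OH is held in the hydrogen bond to the ketone, which gives 21.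

2. Step 11. Protodeboronation and oxidative homocoupling of the electron-rich boronic acid may outrun insertion of the electron-rich chromone, or the aryl group may be delivered to both faces. The fallback closes ring C by oxa-Michael addition and takes the configuration from a resolution; it sets out from bromide 26 (through aryllithium 27) and acetophenone 21 and returns at 30. Aryllithium 27 is quenched with DMF to give 3,4-bis(tert-butyldimethylsilyloxy)benzaldehyde F2. Pyrrolidine-mediated Claisen–Schmidt condensation with 21 (EtOH, rt) gives (E)-3-[3,4-bis(tert-butyldimethylsilyloxy)phenyl]-1-[2-hydroxy-3-[(E)-4-(tert-butyldimethylsilyloxy)-3-methylbut-2-enyl]-4-(triisopropylsilyloxy)phenyl]prop-2-en-1-one F3. This closes under the same mildly basic conditions, completed with NaOAc in warm EtOH, to the racemic flavanone rac-30 F4. Preparative HPLC on a chiral stationary phase separates the 2S enantiomer, which is 30, from the (2R)-enantiomer of 30 F5, which is re-equilibrated through F3 with mild base and resolved again.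

3. Step 12. Fluoride may open ring C by retro-oxa-Michael reaction and erode the C2 configuration while the slow primary alkyl silyl ether is still being cleaved, and the freed catechol may oxidise in air during the long exposure. The fallback removes the slow silyl groups before the stereocentre exists; it sets out from chromone 24 and returns at 31. Bu4NF/AcOH in THF converts 24 into 7-hydroxy-8-[(E)-4-hydroxy-3-methylbut-2-enyl]-4H-chromen-4-one F6. Conjugate addition of 29 under the conditions of step 11, which should tolerate the free phenol and alcohol in the aqueous cationic palladium system, gives (2S)-2-[3,4-bis(tert-butyldimethylsilyloxy)phenyl]-7-hydroxy-8-[(E)-4-hydroxy-3-methylbut-2-enyl]chroman-4-one F7. The two remaining aryl silyl ethers are then cleaved by KHF2 in MeOH at rt, a brief and nearly neutral treatment, to give 31.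

**Further compounds**

F1 | step 7 | 1-[2,4-dihydroxy-3-[(E)-4-(tert-butyldimethylsilyloxy)-3-methylbut-2-enyl]phenyl]ethanone | C/C(=C\Cc1c(O)ccc(C(C)=O)c1O)CO[Si](C)(C)C(C)(C)C
F2 | step 11 | 3,4-bis(tert-butyldimethylsilyloxy)benzaldehyde | O=Cc1ccc(O[Si](C)(C)C(C)(C)C)c(O[Si](C)(C)C(C)(C)C)c1
F3 | step 11 | (E)-3-[3,4-bis(tert-butyldimethylsilyloxy)phenyl]-1-[2-hydroxy-3-[(E)-4-(tert-butyldimethylsilyloxy)-3-methylbut-2-enyl]-4-(triisopropylsilyloxy)phenyl]prop-2-en-1-one | C/C(=C\Cc1c(O[Si](C(C)C)(C(C)C)C(C)C)ccc(C(=O)/C=C/c2ccc(O[Si](C)(C)C(C)(C)C)c(O[Si](C)(C)C(C)(C)C)c2)c1O)CO[Si](C)(C)C(C)(C)C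
F4 | step 11 | rac-2-[3,4-bis(tert-butyldimethylsilyloxy)phenyl]-8-[(E)-4-(tert-butyldimethylsilyloxy)-3-methylbut-2-enyl]-7-(triisopropylsilyloxy)chroman-4-one | C/C(=C\Cc1c(O[Si](C(C)C)(C(C)C)C(C)C)ccc2c1OC(c1ccc(O[Si](C)(C)C(C)(C)C)c(O[Si](C)(C)C(C)(C)C)c1)CC2=O)CO[Si](C)(C)C(C)(C)C
F5 | step 11 | (2R)-2-[3,4-bis(tert-butyldimethylsilyloxy)phenyl]-8-[(E)-4-(tert-butyldimethylsilyloxy)-3-methylbut-2-enyl]-7-(triisopropylsilyloxy)chroman-4-one | C/C(=C\Cc1c(O[Si](C(C)C)(C(C)C)C(C)C)ccc2c1O[C@@H](c1ccc(O[Si](C)(C)C(C)(C)C)c(O[Si](C)(C)C(C)(C)C)c1)CC2=O)CO[Si](C)(C)C(C)(C)C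
F6 | step 12 | 7-hydroxy-8-[(E)-4-hydroxy-3-methylbut-2-enyl]-4H-chromen-4-one | C/C(=C\Cc1c(O)ccc2c1OC=CC2=O)CO
F7 | step 12 | (2S)-2-[3,4-bis(tert-butyldimethylsilyloxy)phenyl]-7-hydroxy-8-[(E)-4-hydroxy-3-methylbut-2-enyl]chroman-4-one | C/C(=C\Cc1c(O)ccc2c1O[C@H](c1ccc(O[Si](C)(C)C(C)(C)C)c(O[Si](C)(C)C(C)(C)C)c1)CC2=O)CO
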